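**Strategy.** Ring A is disconnected from the pyrone core at C4a–C5 and C8–C8a. The key step exploits the fact that C5, C6, C7 and C8 of ring A bear OH, H, OMe and OMe, the pattern of a 1,1,3,4-tetraoxygenated butadiene, while C4a=C8a is the enone bond of a 4-pyranone (ring C). A polarised [4+2] cycloaddition of a trimethoxy silyl ketene acetal diene to a 2-aryl-5-(phenylsulfinyl)-4-pyranone, followed in the same flask by loss of benzenesulfenic acid and methoxytrimethylsilane, should build ring A with the free 5-OH and both methyl ethers in place. The pyranone precursor carries the complete 2,5-dimethoxyphenyl ring B and a sulfoxide at the future C4a.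

Key step: step 6

Remark: the target has no stereogenic element, so the single-enantiomer requirement needs no stereocontrol; sulfoxide 7 is used as the racemate and transient centres are drawn without absolute meaning.

**Step 1**
Reactants: 1 1-(phenylthio)propan-2-one; 2 N,N-dimethylformamide dimethyl acetal
Product: 3 (Z)-4-(dimethylamino)-3-(phenylthio)but-3-en-2-one (alkene geometry immaterial)
Conditions: 2 (1.2 equiv), toluene, 80 °C
Reagents that add atoms: none
Why: The methylene between the carbonyl and sulfur is by far the most acidic C–H site, so the amide acetal should condense there with loss of methanol (enaminone formation by aminomethylenation); placing the one-carbon unit on the thio ketone before the aryl ketone is attached avoids condensation at the doubly activated central methylene of a 1,3-diketone.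

**Step 2**
Reactants: 3 (Z)-4-(dimethylamino)-3-(phenylthio)but-3-en-2-one; 4 2,5-dimethoxybenzoyl chloride
Product: 6 2-(2,5-dimethoxyphenyl)-5-(phenylthio)-4H-pyran-4-one, via diketo enaminone 5 (not isolated)
Conditions: LiHMDS (2.1 equiv), THF, −78 °C; then 4, −78 °C → rt; then 2 M HCl, rt
Reagents that add atoms: none
Why: LiHMDS deprotonates the methyl group of the vinylogous amide, the lithium enolate is C-acylated by the aroyl chloride (crossed Claisen acylation, the second equivalent of base taking up the acidic diketone), and acid then drives 6-endo addition of the enol oxygen to the aminomethylene carbon with loss of dimethylamine (addition–elimination), the established enaminone route to γ-pyrones.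

**Step 3**
Reactants: 6 2-(2,5-dimethoxyphenyl)-5-(phenylthio)-4H-pyran-4-one
Product: 7 2-(2,5-dimethoxyphenyl)-5-(phenylsulfinyl)-4H-pyran-4-one (racemic at sulfur)
Conditions: mCPBA (1.0 equiv), CH2Cl2, −20 → 0 °C
Reagents that add atoms: mCPBA, OOC(=O)c1cccc(Cl)c1
Why: Sulfur is the most nucleophilic site and both pyranone C=C bonds are electron-poor, so one equivalent of peracid at low temperature should stop at the sulfoxide (chemoselective sulfide S-oxidation); the new sulfur stereocentre forms as a racemate, which is acceptable because it is lost in step 6.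

**Step 4**
Reactants: 8 methyl 4-methoxy-3-oxobutanoate
Product: 10 methyl (E)-3,4-dimethoxybut-2-enoate, via dimethyl ketal 9 (not isolated)
Conditions: HC(OMe)3 (neat, 1.5 equiv), cat. H2SO4, rt; then cat. TsOH, distil
Reagents that add atoms: trimethyl orthoformate, COC(OC)OC
Why: Acid-catalysed ketalisation of the ketone by the orthoester and thermal loss of methanol from ketal 9 towards the ester should give the conjugated β-methoxy enoate (enol ether formation via orthoformate), the E isomer with OMe anti to the ester being the thermodynamic product.

**Step 5**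
Reactants: 10 methyl (E)-3,4-dimethoxybut-2-enoate
Product: 11 (1Z,3Z)-1,3,4-trimethoxy-1-(trimethylsilyloxy)buta-1,3-diene
Conditions: LDA (1.1 equiv), THF, −78 °C; TMSCl, −78 → 0 °C; non-aqueous work-up (pentane, filtration), used at once
Reagents that add atoms: chlorotrimethylsilane, C[Si](C)(C)Cl
Why: Kinetic γ-deprotonation of the β-methoxy enoate by LDA gives the extended ester dienolate, which the hard silyl chloride traps on oxygen (the standard preparation of Brassard-type vinylketene acetals); the 4-methoxy group should settle anti to C2 for steric reasons, which is the geometry a cycloaddition needs, and the ketene acetal geometry is irrelevant.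

**Step 6**
Reactants: 7 2-(2,5-dimethoxyphenyl)-5-(phenylsulfinyl)-4H-pyran-4-one; 11 (1Z,3Z)-1,3,4-trimethoxy-1-(trimethylsilyloxy)buta-1,3-diene
Product: 15 5-hydroxy-7,8,2',5'-tetramethoxyflavone (the target), via cis-fused cycloadduct 12 (not isolated), via dihydrochromenone ketal 13 (not isolated), via chromene-4,5-dione tautomer 14 (not isolated)
Conditions: 11 (2.5 equiv), toluene, Ar, rt → 80 °C; then 1 M HCl, THF, rt
Reagents that add atoms: none
Why: Proposed new method: the electron-rich vinylketene acetal 11 should add to the pyranone C5=C6 bond of 7, whose LUMO is lowered by the C4 carbonyl and the sulfinyl group together, in a polarised, asynchronous normal-demand [4+2] cycloaddition in which the CH(OMe) terminus of 11 bonds to pyranone C6 (β to both C=O and S=O) and the ketene-acetal carbon to the sulfinyl-bearing C5; the closest known reaction type is the Diels–Alder addition of Brassard-type 1,1,3-trioxygenated dienes to sulfinylquinones and of siloxydienes to 3-sulfinyl- or 3-acylchromones with eliminative aromatisation, which has not been shown for a monocyclic 3-sulfinyl-4-pyranone. Ring A closes as a six-membered carbocycle by intermolecular [4+2] annulation, forming C8–C8a and C5–C4a (flavone numbering) and giving the cis-fused adduct 12. Suprafacial addition places the sulfinyl group and the 8a-hydrogen on the same face, so thermal syn-elimination of benzenesulfenic acid gives 13, collapse of the mixed methyl silyl ketal with loss of methoxytrimethylsilane gives dienone 14, and enolisation gives the hydrogen-bonded 5-phenol 15. No stereocentre survives: the transient centres at C4a, C5, C8, C8a and sulfur and both diene geometries are erased on aromatisation, so endo/exo and facial selectivity do not matter. What is needed is head-to-tail regiochemistry and reaction at C5=C6 rather than at the aryl-substituted C2=C3 bond; the first follows from the matched polarisation of the diene (nucleophilic C4) and the sulfinyl enone (electrophilic C6), the second from the sulfinyl group activating only its own double bond. The acidic work-up cleaves any aryl silyl ether or residual ketal so that partially aromatised material converges on 15.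

**Compound list**
1 | 1-(phenylthio)propan-2-one | CC(=O)CSc1ccccc1 | starting material
2 | N,N-dimethylformamide dimethyl acetal | COC(OC)N(C)C | starting material
3 | (Z)-4-(dimethylamino)-3-(phenylthio)but-3-en-2-one | CC(=O)/C(Sc1ccccc1)=C/N(C)C | intermediate
4 | 2,5-dimethoxybenzoyl chloride | COc1ccc(OC)c(C(=O)Cl)c1 | starting material
5 | (Z)-1-(2,5-dimethoxyphenyl)-5-(dimethylamino)-4-(phenylthio)pent-4-ene-1,3-dione | COc1ccc(OC)c(C(=O)CC(=O)/C(Sc2ccccc2)=C/N(C)C)c1 | intermediate (not isolated)
6 | 2-(2,5-dimethoxyphenyl)-5-(phenylthio)-4H-pyran-4-one | COc1ccc(OC)c(-c2cc(=O)c(Sc3ccccc3)co2)c1 | intermediate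
7 | 2-(2,5-dimethoxyphenyl)-5-(phenylsulfinyl)-4H-pyran-4-one (racemic, one enantiomer drawn) | O=c1cc(-c2cc(OC)ccc2OC)occ1[S@](=O)c1ccccc1 | intermediate
8 | methyl 4-methoxy-3-oxobutanoate | COCC(=O)CC(=O)OC | starting material
9 | methyl 3,3,4-trimethoxybutanoate | COCC(OC)(OC)CC(=O)OC | intermediate (not isolated)
10 | methyl (E)-3,4-dimethoxybut-2-enoate | COC/C(OC)=C\C(=O)OC | intermediate
11 | (1Z,3Z)-1,3,4-trimethoxy-1-(trimethylsilyloxy)buta-1,3-diene | CO/C=C(OC)/C=C(/OC)O[Si](C)(C)C | intermediate
12 | 2-(2,5-dimethoxyphenyl)-5,7,8-trimethoxy-4a-(phenylsulfinyl)-5-(trimethylsilyloxy)-4a,5,8,8a-tetrahydro-4H-chromen-4-one (racemic; cis ring fusion, sulfinyl and 8a-H on the same face; mixture at C5, C8 and S) | COc1ccc(OC)c(C2=CC(=O)[C@]3(S(=O)c4ccccc4)C(OC)(O[Si](C)(C)C)C=C(OC)C(OC)[C@@H]3O2)c1 | intermediate (not isolated)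
13 | 2-(2,5-dimethoxyphenyl)-5,7,8-trimethoxy-5-(trimethylsilyloxy)-5,8-dihydro-4H-chromen-4-one (mixture of stereoisomers at C5 and C8) | COc1ccc(OC)c(C2=CC(=O)C3=C(O2)C(OC)C(OC)=CC3(OC)O[Si](C)(C)C)c1 | intermediate (not isolated)
14 | 2-(2,5-dimethoxyphenyl)-7,8-dimethoxy-8H-chromene-4,5-dione (racemic at C8) | COc1ccc(OC)c(C2=CC(=O)C3=C(O2)C(OC)C(OC)=CC3=O)c1 | intermediate (not isolated)
15 | 5-hydroxy-7,8,2',5'-tetramethoxyflavone | COc1ccc(OC)c(-c2cc(=O)c3c(O)cc(OC)c(OC)c3o2)c1 | target

**Totals.** Total step count: 6. Longest linear sequence: 4 steps (steps 1, 2, 3 and 6); the diene branch (steps 4 and 5) joins at step 6.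

**Steps most likely to fail**

1. Step 6 (proposed new method). The process at risk is ring closure: conjugate addition of the diene terminus could be followed by opening of the pyranone ring instead of the second C–C bond formation. The partly aromatic pyranone could also react so slowly that the diene hydrolyses or oligomerises first. Silicon-induced Pummerer-type reduction of the sulfoxide, or loss of trimethylsilanol in place of methoxytrimethylsilane (leaving the 5-oxygen methylated), are further possibilities. The fallback uses known chemistry only, sets out from compound 4 and returns at compound 15, with ring A brought in preformed. Acid chloride 4 would O-acylate 2'-hydroxy-3',4',6'-trimethoxyacetophenone F1 (pyridine, rt) to give 2-acetyl-3,5,6-trimethoxyphenyl 2,5-dimethoxybenzoate F2. Baker–Venkataraman rearrangement (KOH, pyridine, 50 °C) would give 1-(2-hydroxy-3,4,6-trimethoxyphenyl)-3-(2,5-dimethoxyphenyl)propane-1,3-dione F3. Cyclodehydration (H2SO4, AcOH, 100 °C) would give 5,7,8,2',5'-pentamethoxyflavone F4. Chelation-controlled cleavage of the peri 5-methyl ether (BCl3, CH2Cl2, −78 → 0 °C) would then give target 15.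

2. Step 5. The processes at risk are addition of the amide base to the enoate or self-condensation in place of γ-deprotonation, C-silylation, and hydrolysis of the ketene acetal during isolation. The fallback sets out from compound 8 and returns at compound 15, changing the diene to a bis-silyl enol ether. Keto ester 8 would be silylated (Et3N, TMSCl, Et2O) to methyl (Z)-4-methoxy-3-(trimethylsilyloxy)but-2-enoate F5. A second silylation (LDA, THF, −78 °C; TMSCl) would give (1Z,3Z)-1,4-dimethoxy-1,3-bis(trimethylsilyloxy)buta-1,3-diene F6. Cycloaddition of F6 to sulfoxide 7 under the conditions of step 6 should give, after the acidic work-up, 5,7-dihydroxy-8,2',5'-trimethoxyflavone F7. Its non-chelated 7-hydroxyl would be methylated selectively (Me2SO4, 1.05 equiv, K2CO3, acetone, rt) to give 15, the hydrogen-bonded 5-OH staying free.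

3. Step 2. The processes at risk are O-acylation or double acylation of the enolate, quenching of unreacted enolate by proton transfer from the diketone product, and incomplete ring closure. The fallback sets out from compound 1 and returns at compound 6, assembling the chain by classical polycarbonyl dianion chemistry. The dianion of 1 (NaH, then n-BuLi, THF, 0 °C) would be aroylated at its methyl terminus by methyl 2,5-dimethoxybenzoate F8 to give 1-(2,5-dimethoxyphenyl)-4-(phenylthio)butane-1,3-dione F9. The dianion of F9 (LDA, 2.2 equiv, THF, −78 °C), nucleophilic at the sulfur-bearing terminal carbon, would be formylated with ethyl formate to 5-(2,5-dimethoxyphenyl)-3,5-dioxo-2-(phenylthio)pentanal F10. Acid (TFA, CH2Cl2, rt) would cyclodehydrate F10 to sulfide 6, which continues with step 3.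

**Further compounds**
F1 | step 6 | 2'-hydroxy-3',4',6'-trimethoxyacetophenone | CC(=O)c1c(O)c(OC)c(OC)cc1OC
F2 | step 6 | 2-acetyl-3,5,6-trimethoxyphenyl 2,5-dimethoxybenzoate | CC(=O)c1c(OC(=O)c2cc(OC)ccc2OC)c(OC)c(OC)cc1OC
F3 | step 6 | 1-(2-hydroxy-3,4,6-trimethoxyphenyl)-3-(2,5-dimethoxyphenyl)propane-1,3-dione | COc1ccc(OC)c(C(=O)CC(=O)c2c(O)c(OC)c(OC)cc2OC)c1
F4 | step 6 | 5,7,8,2',5'-pentamethoxyflavone | COc1ccc(OC)c(-c2cc(=O)c3c(OC)cc(OC)c(OC)c3o2)c1
F5 | step 5 | methyl (Z)-4-methoxy-3-(trimethylsilyloxy)but-2-enoate | COC/C(O[Si](C)(C)C)=C/C(=O)OC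
F6 | step 5 | (1Z,3Z)-1,4-dimethoxy-1,3-bis(trimethylsilyloxy)buta-1,3-diene | CO/C=C(O[Si](C)(C)C)/C=C(/OC)O[Si](C)(C)C
F7 | step 5 | 5,7-dihydroxy-8,2',5'-trimethoxyflavone | COc1ccc(OC)c(-c2cc(=O)c3c(O)cc(O)c(OC)c3o2)c1
F8 | step 2 | methyl 2,5-dimethoxybenzoate (commercial) | COc1ccc(OC)c(C(=O)OC)c1
F9 | step 2 | 1-(2,5-dimethoxyphenyl)-4-(phenylthio)butane-1,3-dione | COc1ccc(OC)c(C(=O)CC(=O)CSc2ccccc2)c1
F10 | step 2 | 5-(2,5-dimethoxyphenyl)-3,5-dioxo-2-(phenylthio)pentanal (racemic, largely enolised, keto form drawn) | COc1ccc(OC)c(C(=O)CC(=O)C(C=O)Sc2ccccc2)c1
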